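**Retrosynthetic overview**
1. Target 44 ⇐ bis-silyl acid 43 ⇐ aldehyde 40 (Mannich methylenation, Pinnick oxidation); the C8 ester comes from syn-diol 36 and Z-acid 20 (fragment C).
2. 36 ⇐ enone 32 through four face-controlled events: Luche reduction, hydroxyl-directed epoxidation, semipinacol 1,2-hydride shift, bulky-hydride reduction.
3. The only carbocycle is closed at C7–C8 by intramolecular aldol condensation of keto-aldehyde 29.
4. 29 ⇐ δ-lactone 25 + Grignard reagent 27; 25 ⇐ enantioselective Ireland–Claisen rearrangement of ester 21, which sets C5 and the quaternary C10.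
5. 21 ⇐ allylic alcohol 5 (fragment A) + acid 10 (fragment B). Rings form in the order δ-lactone (temporary), cyclohexene (aldol), epoxide (temporary).

Locants and abbreviations: C10 = ring C(Me)(vinyl), C9 = ring CH2, C8 = ring C–O(acyl), C7 = ring C bearing the acrylic acid (C11, C12, methylene C13), C6 = ring C–OH, C5 = ring C bearing the hydroxypropenyl group. "Vinyl face" and "methyl face" are the ring faces carrying the C10 vinyl and C10 methyl groups. TES = triethylsilyl, TBS = tert-butyldimethylsilyl, TBSO/TESO = the silyloxy groups.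

Assumption: the (4S,5S)-diazaborolidine controller of step 14 is taken to give the (2R,3R)-acid 23; if its sense proved opposite, the (4R,5R)-enantiomer would be used in the same step.

**Fragment A**

Step 1
Reactants: 1 but-3-yn-1-ol
Product: 2 (but-3-yn-1-yloxy)triethylsilane
Conditions: Et3SiCl, imidazole, CH2Cl2, 0 → 23 °C
Reagents that add atoms: chlorotriethylsilane, CC[Si](CC)(CC)Cl
Why: Imidazole-promoted O-silylation masks the alcohol as a TES ether that survives the organoaluminium steps and can later be removed in the presence of TBS.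

Step 2
Reactants: 2 (but-3-yn-1-yloxy)triethylsilane
Product: 4 ethyl (2E)-3-methyl-5-(triethylsilyloxy)pent-2-enoate, via alkenylalane 3 (not isolated)
Conditions: Me3Al, Cp2ZrCl2 (25 mol %), CH2Cl2, 0 → 23 °C; then ClCO2Et, 0 → 23 °C
Reagents that add atoms: trimethylaluminium, C[Al](C)C; ethyl chloroformate, CCOC(=O)Cl
Why: Negishi carboalumination adds methyl and aluminium syn across the alkyne with aluminium at the terminus, and acylation of the alkenylalane goes with retention, so only the E trisubstituted alkene forms.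

Step 3
Reactants: 4 ethyl (2E)-3-methyl-5-(triethylsilyloxy)pent-2-enoate
Product: 5 (2E)-3-methyl-5-(triethylsilyloxy)pent-2-en-1-ol
Conditions: i-Bu2AlH, CH2Cl2, −78 °C; aq. potassium sodium tartrate
Reagents that add atoms: none
Why: Aluminium hydride 1,2-reduction of the enoate gives the allylic alcohol (fragment A) without touching alkene geometry or the silyl ether.

**Fragment B**

Step 4
Reactants: 6 4-methoxy-2-methylidene-4-oxobutanoic acid
Product: 8 methyl 3-(hydroxymethyl)but-3-enoate, via mixed anhydride 7 (not isolated)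
Conditions: i-BuOCOCl, N-methylmorpholine, THF, −15 °C; then NaBH4, H2O, 0 °C
Reagents that add atoms: none
Why: Mixed carbonic anhydride activation touches only the free acid, which borohydride then reduces to the primary alcohol while the methyl ester is inert.

Step 5
Reactants: 8 methyl 3-(hydroxymethyl)but-3-enoate
Product: 9 methyl 3-({[tert-butyl(dimethyl)silyl]oxy}methyl)but-3-enoate
Conditions: t-BuMe2SiCl, imidazole, DMF, 0 → 23 °C
Reagents that add atoms: tert-butyl(chloro)dimethylsilane, CC(C)(C)[Si](C)(C)Cl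
Why: O-silylation blocks the γ-hydroxyl, which would otherwise lactonise, as a TBS ether that lasts to the final step.

Step 6
Reactants: 9 methyl 3-({[tert-butyl(dimethyl)silyl]oxy}methyl)but-3-enoate
Product: 10 3-({[tert-butyl(dimethyl)silyl]oxy}methyl)but-3-enoic acid
Conditions: LiOH·H2O, THF/H2O 3:1, 0 °C; then 1 M HCl to pH 4
Reagents that add atoms: lithium hydroxide, [Li+].[OH-]
Why: Saponification of the unhindered methyl ester at 0 °C is faster than base-induced migration of the 1,1-disubstituted alkene into conjugation, giving fragment B.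

**Fragment C**

Step 7
Reactants: 11 (2Z)-but-2-ene-1,4-diol
Product: 12 (2Z)-but-2-ene-1,4-diyl diacetate
Conditions: Ac2O, pyridine, DMAP (cat.), CH2Cl2, 0 → 23 °C
Reagents that add atoms: acetic anhydride, CC(=O)OC(C)=O
Why: Nucleophile-catalysed acetylation of the bulk diol installs the acetate that ends up in the side chain of the target.

Step 8
Reactants: 12 (2Z)-but-2-ene-1,4-diyl diacetate
Product: 14 2-oxoethyl acetate, via ozonide 13 (not isolated)
Conditions: O3, CH2Cl2, −78 °C; then Me2S, −78 → 23 °C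
Reagents that add atoms: ozone, [O-][O+]=O
Why: Ozonolysis with reductive work-up cleaves the symmetrical alkene into two equivalents of the same aldehyde.

Step 9
Reactants: 15 diphenyl phosphonate; 16 tert-butyl bromoacetate
Product: 17 tert-butyl (diphenoxyphosphoryl)acetate
Conditions: Et3N, CH2Cl2, 0 → 23 °C
Reagents that add atoms: none
Why: Michaelis–Becker-type P-alkylation of the phosphite by the α-bromo ester gives the diaryl phosphonate needed for a Z-selective olefination.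

Step 10
Reactants: 17 tert-butyl (diphenoxyphosphoryl)acetate
Product: 18 tert-butyl 2-(diphenoxyphosphoryl)propanoate
Conditions: KOt-Bu, MeI, DMSO, 23 °C
Reagents that add atoms: iodomethane, CI
Why: SN2 C-methylation of the stabilised phosphonate carbanion adds the 2-methyl group; the new centre is racemic and is destroyed in step 11.

Step 11
Reactants: 18 tert-butyl 2-(diphenoxyphosphoryl)propanoate; 14 2-oxoethyl acetate
Product: 19 tert-butyl (2Z)-4-(acetyloxy)-2-methylbut-2-enoate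
Conditions: NaH, THF, −78 → 0 °C
Reagents that add atoms: none
Why: Ando-type Horner–Wadsworth–Emmons olefination, in which the electron-poor diaryl phosphonate eliminates from the kinetic adduct before it equilibrates, gives the Z trisubstituted enoate.

Step 12
Reactants: 19 tert-butyl (2Z)-4-(acetyloxy)-2-methylbut-2-enoate
Product: 20 (2Z)-4-(acetyloxy)-2-methylbut-2-enoic acid
Conditions: CF3CO2H/CH2Cl2 1:4, 0 → 23 °C
Reagents that add atoms: none
Why: Acidolysis of the tert-butyl ester frees the acid (fragment C) without touching the acetate or the Z alkene, and the acetate keeps the acid from closing to the butenolide.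

**Main line**

Step 13
Reactants: 5 (2E)-3-methyl-5-(triethylsilyloxy)pent-2-en-1-ol; 10 3-({[tert-butyl(dimethyl)silyl]oxy}methyl)but-3-enoic acid
Product: 21 (2E)-3-methyl-5-(triethylsilyloxy)pent-2-en-1-yl 3-({[tert-butyl(dimethyl)silyl]oxy}methyl)but-3-enoate
Conditions: PPh3, i-PrO2CN=NCO2i-Pr, THF, 0 → 23 °C
Reagents that add atoms: none
Why: Mitsunobu esterification joins fragments A and B by SN2 attack of the carboxylate at the primary allylic carbon without base, so the β,γ-unsaturated acid is not isomerised.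

Step 14
Reactants: 21 (2E)-3-methyl-5-(triethylsilyloxy)pent-2-en-1-yl 3-({[tert-butyl(dimethyl)silyl]oxy}methyl)but-3-enoate
Product: 25 (3R,4R)-3-[3-(TBSO)prop-1-en-2-yl]-4-ethenyl-4-methyloxan-2-one, via boron ketene acetal 22 (not isolated), via Claisen acid 23 (not isolated), via hydroxy acid 24 (not isolated)
Conditions: (4S,5S)-2-bromo-1,3-bis{[3,5-bis(trifluoromethyl)phenyl]sulfonyl}-4,5-diphenyl-1,3,2-diazaborolidine (from (1S,2S)-N,N'-bis{[3,5-bis(trifluoromethyl)phenyl]sulfonyl}-1,2-diphenylethane-1,2-diamine and BBr3), i-Pr2NEt, CH2Cl2, −78 °C; then −20 → 4 °C, 72 h; then AcOH/THF/H2O 3:1:1, 23 °C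
Reagents that add atoms: none
Why: Enantioselective Ireland–Claisen rearrangement in which the Z(O) boron enolate and the E alkene pass through a chair transition state that sets C5 and the quaternary C10 with the side chain and the vinyl group in the relative sense needed, the chiral diazaborolidine selects one enantiomeric chair, and the acidic work-up removes the primary TES group so the δ-hydroxy acid lactonises.

Step 15
Reactants: 25 (3R,4R)-3-[3-(TBSO)prop-1-en-2-yl]-4-ethenyl-4-methyloxan-2-one; 26 2-(2-bromoethyl)-1,3-dioxolane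
Product: 28 (4R,5R)-4-[3-(TBSO)prop-1-en-2-yl]-1-(1,3-dioxolan-2-yl)-5-(2-hydroxyethyl)-5-methylhept-6-en-3-one, via Grignard reagent 27 (not isolated)
Conditions: 26, Mg, THF, 25 °C; then 25, THF, −78 → −20 °C; aq. NH4Cl
Reagents that add atoms: none
Why: Grignard addition to the hindered δ-lactone stops after one addition because the magnesium hemiketal alkoxide collapses to the ketone only on work-up, which brings in C7, C11 and C12 with C12 masked as an acetal.

Step 16
Reactants: 28 (4R,5R)-4-[3-(TBSO)prop-1-en-2-yl]-1-(1,3-dioxolan-2-yl)-5-(2-hydroxyethyl)-5-methylhept-6-en-3-one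
Product: 29 (3R,4R)-4-[3-(TBSO)prop-1-en-2-yl]-7-(1,3-dioxolan-2-yl)-3-ethenyl-3-methyl-5-oxoheptanal
Conditions: Dess–Martin periodinane, pyridine, CH2Cl2, 0 → 23 °C
Reagents that add atoms: none
Why: Dess–Martin oxidation gives the C8 aldehyde under buffered, non-enolising conditions that spare the acetal, the silyl ether and the C5 stereocentre.

Step 17
Reactants: 29 (3R,4R)-4-[3-(TBSO)prop-1-en-2-yl]-7-(1,3-dioxolan-2-yl)-3-ethenyl-3-methyl-5-oxoheptanal
Product: 32 (5R,6R)-6-[3-(TBSO)prop-1-en-2-yl]-2-(1,3-dioxolan-2-ylmethyl)-5-ethenyl-5-methylcyclohex-2-en-1-one, via lithium aldolate 30 (not isolated), via mesylate 31 (not isolated)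
Conditions: LiN(SiMe3)2, THF, −78 °C; then MeSO2Cl, Et3N, −78 → 0 °C
Reagents that add atoms: none
Why: Intramolecular aldol condensation closes the cyclohexane ring, since the kinetic enolate at the unhindered C7 methylene can reach the C8 aldehyde only in a six-membered mode, and mesylation with E1cB elimination of the aldolate gives the enone so that no new stereocentre has to be controlled here and C5 never meets equilibrating base.

Step 18
Reactants: 32 (5R,6R)-6-[3-(TBSO)prop-1-en-2-yl]-2-(1,3-dioxolan-2-ylmethyl)-5-ethenyl-5-methylcyclohex-2-en-1-one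
Product: 33 (1S,5R,6R)-6-[3-(TBSO)prop-1-en-2-yl]-2-(1,3-dioxolan-2-ylmethyl)-5-ethenyl-5-methylcyclohex-2-en-1-ol
Conditions: NaBH4, CeCl3·7H2O, MeOH, −78 °C
Reagents that add atoms: none
Why: Luche 1,2-reduction delivers hydride to C6 on the methyl face, away from the adjacent C5 side chain and the pseudo-axial vinyl group, so the new 6-OH is cis to both.

Step 19
Reactants: 33 (1S,5R,6R)-6-[3-(TBSO)prop-1-en-2-yl]-2-(1,3-dioxolan-2-ylmethyl)-5-ethenyl-5-methylcyclohex-2-en-1-ol
Product: 34 (1S,2S,3R,4R,6R)-3-[3-(TBSO)prop-1-en-2-yl]-1-(1,3-dioxolan-2-ylmethyl)-4-ethenyl-4-methyl-7-oxabicyclo[4.1.0]heptan-2-ol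
Conditions: VO(acac)2 (5 mol %), t-BuOOH, CH2Cl2, 0 → 23 °C
Reagents that add atoms: tert-butyl hydroperoxide, CC(C)(C)OO
Why: Hydroxyl-directed vanadium-catalysed epoxidation puts oxygen on the allylic C7=C8 bond from the face of the 6-OH, which fixes the future 8-oxygen cis to it and leaves the non-allylic alkenes alone.

Step 20
Reactants: 34 (1S,2S,3R,4R,6R)-3-[3-(TBSO)prop-1-en-2-yl]-1-(1,3-dioxolan-2-ylmethyl)-4-ethenyl-4-methyl-7-oxabicyclo[4.1.0]heptan-2-ol
Product: 35 (2R,3R,5R,6R)-2-[3-(TBSO)prop-1-en-2-yl]-6-(1,3-dioxolan-2-ylmethyl)-3-ethenyl-5-hydroxy-3-methylcyclohexan-1-one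
Conditions: BF3·OEt2 (0.2 equiv), CH2Cl2, −78 °C
Reagents that add atoms: none
Why: Lewis-acid semipinacol rearrangement of the 2,3-epoxy alcohol, in which the tertiary C7–O bond ionises and the C6 hydrogen shifts to C7 on the methyl face (1,2-hydride shift anti to the leaving oxygen), leaves the C7 side chain cis to the retained 8-OH and makes C6 a ketone.

Step 21
Reactants: 35 (2R,3R,5R,6R)-2-[3-(TBSO)prop-1-en-2-yl]-6-(1,3-dioxolan-2-ylmethyl)-3-ethenyl-5-hydroxy-3-methylcyclohexan-1-one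
Product: 36 (1R,2R,3S,4R,5R)-4-[3-(TBSO)prop-1-en-2-yl]-2-(1,3-dioxolan-2-ylmethyl)-5-ethenyl-5-methylcyclohexane-1,3-diol
Conditions: LiBH(s-Bu)3, THF, −78 °C; then H2O
Reagents that add atoms: none
Why: Bulky-hydride reduction of the ketone, whose vinyl face is shielded by the axial 8-OH and the axial vinyl group while both flanking side chains are equatorial, brings hydride in from the methyl face and gives the axial 6-OH cis to all its neighbours.

Step 22
Reactants: 36 (1R,2R,3S,4R,5R)-4-[3-(TBSO)prop-1-en-2-yl]-2-(1,3-dioxolan-2-ylmethyl)-5-ethenyl-5-methylcyclohexane-1,3-diol; 20 (2Z)-4-(acetyloxy)-2-methylbut-2-enoic acid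
Product: 38 (1R,2S,3S,4R,5R)-4-[3-(TBSO)prop-1-en-2-yl]-2-(1,3-dioxolan-2-ylmethyl)-5-ethenyl-3-hydroxy-5-methylcyclohexyl (2Z)-4-(acetyloxy)-2-methylbut-2-enoate, via mixed anhydride 37 (not isolated)
Conditions: 20, 2,4,6-Cl3C6H2COCl, Et3N, THF, 0 °C; then 36, DMAP (0.3 equiv), PhMe, 0 → 23 °C
Reagents that add atoms: none
Why: Yamaguchi esterification acylates the 8-OH, which has a CH2 neighbour, in preference to the 6-OH wedged between two branched carbons, and the mild conditions keep the Z geometry of the acyl group.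

Step 23
Reactants: 38 (1R,2S,3S,4R,5R)-4-[3-(TBSO)prop-1-en-2-yl]-2-(1,3-dioxolan-2-ylmethyl)-5-ethenyl-3-hydroxy-5-methylcyclohexyl (2Z)-4-(acetyloxy)-2-methylbut-2-enoate
Product: 40 (1R,2R,3S,4R,5R)-4-[3-(TBSO)prop-1-en-2-yl]-5-ethenyl-5-methyl-2-(2-oxoethyl)-3-(triethylsilyloxy)cyclohexyl (2Z)-4-(acetyloxy)-2-methylbut-2-enoate, via collidinium salt 39 (not isolated)
Conditions: Et3SiOTf, 2,4,6-collidine, CH2Cl2, 0 °C; then H2O, 23 °C
Reagents that add atoms: triethylsilyl trifluoromethanesulfonate, CC[Si](CC)(CC)OS(=O)(=O)C(F)(F)F; water, O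
Why: The silyl triflate silylates the hindered 6-OH and, with collidine, opens the dioxolane to a pyridinium N,O-acetal that water hydrolyses to the aldehyde, a non-acidic acetal cleavage that keeps silyl ethers, esters and alkenes.

Step 24
Reactants: 40 (1R,2R,3S,4R,5R)-4-[3-(TBSO)prop-1-en-2-yl]-5-ethenyl-5-methyl-2-(2-oxoethyl)-3-(triethylsilyloxy)cyclohexyl (2Z)-4-(acetyloxy)-2-methylbut-2-enoate
Product: 42 (1R,2R,3S,4R,5R)-4-[3-(TBSO)prop-1-en-2-yl]-5-ethenyl-5-methyl-2-(3-oxoprop-1-en-2-yl)-3-(triethylsilyloxy)cyclohexyl (2Z)-4-(acetyloxy)-2-methylbut-2-enoate, via Mannich base 41 (not isolated)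
Conditions: Me2N=CH2 I (dimethylmethylideneammonium iodide), Et3N, CH2Cl2, 23 °C
Reagents that add atoms: N,N-dimethylmethaniminium iodide, C=[N+](C)C.[I-]
Why: Mannich reaction of the aldehyde with the iminium salt followed by elimination of dimethylamine installs the exocyclic methylene C13 next to C12.

Step 25
Reactants: 42 (1R,2R,3S,4R,5R)-4-[3-(TBSO)prop-1-en-2-yl]-5-ethenyl-5-methyl-2-(3-oxoprop-1-en-2-yl)-3-(triethylsilyloxy)cyclohexyl (2Z)-4-(acetyloxy)-2-methylbut-2-enoate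
Product: 43 2-[(1R,2S,3R,4R,6R)-6-{[(2Z)-4-(acetyloxy)-2-methylbut-2-enoyl]oxy}-3-[3-(TBSO)prop-1-en-2-yl]-4-ethenyl-4-methyl-2-(triethylsilyloxy)cyclohexyl]prop-2-enoic acid
Conditions: NaClO2, NaH2PO4, 2-methylbut-2-ene, t-BuOH/H2O, 0 °C
Reagents that add atoms: sodium chlorite, [Na+].[O-]Cl=O
Why: Pinnick oxidation turns the enal into the acrylic acid while the scavenger alkene removes hypochlorous acid before it can attack the other double bonds.

Step 26
Reactants: 43 2-[(1R,2S,3R,4R,6R)-6-{[(2Z)-4-(acetyloxy)-2-methylbut-2-enoyl]oxy}-3-[3-(TBSO)prop-1-en-2-yl]-4-ethenyl-4-methyl-2-(triethylsilyloxy)cyclohexyl]prop-2-enoic acid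
Product: 44 2-[(1S,2S,3R,4R,6R)-6-{[(2Z)-4-(acetyloxy)-2-methylbut-2-enoyl]oxy}-4-ethenyl-2-hydroxy-3-(3-hydroxyprop-1-en-2-yl)-4-methylcyclohexyl]prop-2-enoic acid
Conditions: HF·pyridine, pyridine, THF, 0 → 23 °C
Reagents that add atoms: none
Why: Fluoride-driven desilylation removes the TES and TBS ethers under buffered conditions that leave the acetate, the enoate ester and the free γ-hydroxy acid intact.

**Compound list**
1 | but-3-yn-1-ol | C#CCCO | starting material
2 | (but-3-yn-1-yloxy)triethylsilane | C#CCCO[Si](CC)(CC)CC | intermediate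
3 | dimethyl[(1E)-2-methyl-4-(triethylsilyloxy)but-1-en-1-yl]alumane | C[Al](C)/C=C(\C)CCO[Si](CC)(CC)CC | intermediate (not isolated)
4 | ethyl (2E)-3-methyl-5-(triethylsilyloxy)pent-2-enoate | CCOC(=O)/C=C(\C)CCO[Si](CC)(CC)CC | intermediate
5 | (2E)-3-methyl-5-(triethylsilyloxy)pent-2-en-1-ol (fragment A) | OC/C=C(\C)CCO[Si](CC)(CC)CC | intermediate
6 | 4-methoxy-2-methylidene-4-oxobutanoic acid (monomethyl itaconate) | C=C(CC(=O)OC)C(=O)O | starting material
7 | mixed anhydride of 6 with isobutyl hydrogen carbonate | C=C(CC(=O)OC)C(=O)OC(=O)OCC(C)C | intermediate (not isolated)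
8 | methyl 3-(hydroxymethyl)but-3-enoate | C=C(CO)CC(=O)OC | intermediate
9 | methyl 3-({[tert-butyl(dimethyl)silyl]oxy}methyl)but-3-enoate | C=C(CO[Si](C)(C)C(C)(C)C)CC(=O)OC | intermediate
10 | 3-({[tert-butyl(dimethyl)silyl]oxy}methyl)but-3-enoic acid (fragment B) | C=C(CO[Si](C)(C)C(C)(C)C)CC(=O)O | intermediate
11 | (2Z)-but-2-ene-1,4-diol | OC/C=C\CO | starting material
12 | (2Z)-but-2-ene-1,4-diyl diacetate | CC(=O)OC/C=C\COC(C)=O | intermediate
13 | (1,2,4-trioxolane-3,5-diyl)bis(methylene) diacetate (ozonide) | CC(=O)OCC1OOC(COC(C)=O)O1 | intermediate (not isolated)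
14 | 2-oxoethyl acetate | CC(=O)OCC=O | intermediate
15 | diphenyl phosphonate (diphenyl phosphite) | O=[PH](Oc1ccccc1)Oc1ccccc1 | starting material
16 | tert-butyl bromoacetate | CC(C)(C)OC(=O)CBr | starting material
17 | tert-butyl (diphenoxyphosphoryl)acetate | CC(C)(C)OC(=O)CP(=O)(Oc1ccccc1)Oc1ccccc1 | intermediate
18 | tert-butyl 2-(diphenoxyphosphoryl)propanoate (racemic) | CC(C(=O)OC(C)(C)C)P(=O)(Oc1ccccc1)Oc1ccccc1 | intermediate
19 | tert-butyl (2Z)-4-(acetyloxy)-2-methylbut-2-enoate | CC(=O)OC/C=C(/C)C(=O)OC(C)(C)C | intermediate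
20 | (2Z)-4-(acetyloxy)-2-methylbut-2-enoic acid (fragment C) | CC(=O)OC/C=C(/C)C(=O)O | intermediate
21 | (2E)-3-methyl-5-(triethylsilyloxy)pent-2-en-1-yl 3-({[tert-butyl(dimethyl)silyl]oxy}methyl)but-3-enoate | C=C(CO[Si](C)(C)C(C)(C)C)CC(=O)OC/C=C(\C)CCO[Si](CC)(CC)CC | intermediate
22 | (Z)-O-boryl ketene acetal of 21, boron being part of the (4S,5S)-1,3-bis{[3,5-bis(trifluoromethyl)phenyl]sulfonyl}-4,5-diphenyl-1,3,2-diazaborolidine | C=C(CO[Si](C)(C)C(C)(C)C)/C=C(/OC/C=C(\C)CCO[Si](CC)(CC)CC)OB1N(S(=O)(=O)c2cc(cc(c2)C(F)(F)F)C(F)(F)F)[C@@H](c2ccccc2)[C@H](c2ccccc2)N1S(=O)(=O)c1cc(cc(c1)C(F)(F)F)C(F)(F)F | intermediate (not isolated)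
23 | (2R,3R)-2-[3-(TBSO)prop-1-en-2-yl]-3-methyl-3-[2-(triethylsilyloxy)ethyl]pent-4-enoic acid | C=C[C@@]([C@H](C(=C)CO[Si](C)(C)C(C)(C)C)C(=O)O)(C)CCO[Si](CC)(CC)CC | intermediate (not isolated)
24 | (2R,3R)-2-[3-(TBSO)prop-1-en-2-yl]-3-(2-hydroxyethyl)-3-methylpent-4-enoic acid | C=C[C@@]([C@H](C(=C)CO[Si](C)(C)C(C)(C)C)C(=O)O)(C)CCO | intermediate (not isolated)
25 | (3R,4R)-3-[3-(TBSO)prop-1-en-2-yl]-4-ethenyl-4-methyloxan-2-one | C=C[C@@]1(C)CCOC(=O)[C@H]1C(=C)CO[Si](C)(C)C(C)(C)C | intermediate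
26 | 2-(2-bromoethyl)-1,3-dioxolane | BrCCC1OCCO1 | starting material
27 | [2-(1,3-dioxolan-2-yl)ethyl]magnesium bromide | Br[Mg]CCC1OCCO1 | intermediate (not isolated)
28 | (4R,5R)-4-[3-(TBSO)prop-1-en-2-yl]-1-(1,3-dioxolan-2-yl)-5-(2-hydroxyethyl)-5-methylhept-6-en-3-one | C=C[C@@]([C@H](C(=C)CO[Si](C)(C)C(C)(C)C)C(=O)CCC1OCCO1)(C)CCO | intermediate
29 | (3R,4R)-4-[3-(TBSO)prop-1-en-2-yl]-7-(1,3-dioxolan-2-yl)-3-ethenyl-3-methyl-5-oxoheptanal | C=C[C@@]([C@H](C(=C)CO[Si](C)(C)C(C)(C)C)C(=O)CCC1OCCO1)(C)CC=O | intermediate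
30 | lithium aldolate from C7–C8 ring closure of 29 (3-oxido-cyclohexanone; mixture at C7 and C8) | C=C[C@@]1(C)CC([O-])C(CC2OCCO2)C(=O)[C@H]1C(=C)CO[Si](C)(C)C(C)(C)C.[Li+] | intermediate (not isolated)
31 | O-methanesulfonate of the aldol from 30 (mixture at C7 and C8) | C=C[C@@]1(C)CC(OS(C)(=O)=O)C(CC2OCCO2)C(=O)[C@H]1C(=C)CO[Si](C)(C)C(C)(C)C | intermediate (not isolated)
32 | (5R,6R)-6-[3-(TBSO)prop-1-en-2-yl]-2-(1,3-dioxolan-2-ylmethyl)-5-ethenyl-5-methylcyclohex-2-en-1-one | C=C[C@@]1(C)CC=C(CC2OCCO2)C(=O)[C@H]1C(=C)CO[Si](C)(C)C(C)(C)C | intermediate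
33 | (1S,5R,6R)-6-[3-(TBSO)prop-1-en-2-yl]-2-(1,3-dioxolan-2-ylmethyl)-5-ethenyl-5-methylcyclohex-2-en-1-ol (OH cis to the C5 side chain and to vinyl) | C=C[C@@]1(C)CC=C(CC2OCCO2)[C@@H](O)[C@H]1C(=C)CO[Si](C)(C)C(C)(C)C | intermediate
34 | (1S,2S,3R,4R,6R)-3-[3-(TBSO)prop-1-en-2-yl]-1-(1,3-dioxolan-2-ylmethyl)-4-ethenyl-4-methyl-7-oxabicyclo[4.1.0]heptan-2-ol (epoxide cis to OH) | C=C[C@@]1(C)C[C@H]2O[C@@]2(CC3OCCO3)[C@@H](O)[C@H]1C(=C)CO[Si](C)(C)C(C)(C)C | intermediate
35 | (2R,3R,5R,6R)-2-[3-(TBSO)prop-1-en-2-yl]-6-(1,3-dioxolan-2-ylmethyl)-3-ethenyl-5-hydroxy-3-methylcyclohexan-1-one | C=C[C@@]1(C)C[C@@H](O)[C@@H](CC2OCCO2)C(=O)[C@H]1C(=C)CO[Si](C)(C)C(C)(C)C | intermediate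
36 | (1R,2R,3S,4R,5R)-4-[3-(TBSO)prop-1-en-2-yl]-2-(1,3-dioxolan-2-ylmethyl)-5-ethenyl-5-methylcyclohexane-1,3-diol (all ring substituents except 5-methyl on the vinyl face) | C=C[C@@]1(C)C[C@@H](O)[C@@H](CC2OCCO2)[C@@H](O)[C@H]1C(=C)CO[Si](C)(C)C(C)(C)C | intermediate
37 | (2Z)-4-(acetyloxy)-2-methylbut-2-enoic 2,4,6-trichlorobenzoic anhydride | CC(=O)OC/C=C(/C)C(=O)OC(=O)c1c(Cl)cc(Cl)cc1Cl | intermediate (not isolated)
38 | (1R,2S,3S,4R,5R)-4-[3-(TBSO)prop-1-en-2-yl]-2-(1,3-dioxolan-2-ylmethyl)-5-ethenyl-3-hydroxy-5-methylcyclohexyl (2Z)-4-(acetyloxy)-2-methylbut-2-enoate | C=C[C@@]1(C)C[C@@H](OC(=O)/C(C)=C\COC(C)=O)[C@@H](CC2OCCO2)[C@@H](O)[C@H]1C(=C)CO[Si](C)(C)C(C)(C)C | intermediate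
39 | 2,4,6-trimethylpyridinium N,O-acetal triflate from 38 (6-OTES; C12 bearing collidinium and 2-(triethylsilyloxy)ethoxy) | C=C[C@@]1(C)C[C@@H](OC(=O)/C(C)=C\COC(C)=O)[C@@H](CC(OCCO[Si](CC)(CC)CC)[n+]2c(C)cc(C)cc2C)[C@@H](O[Si](CC)(CC)CC)[C@H]1C(=C)CO[Si](C)(C)C(C)(C)C.[O-]S(=O)(=O)C(F)(F)F | intermediate (not isolated)
40 | (1R,2R,3S,4R,5R)-4-[3-(TBSO)prop-1-en-2-yl]-5-ethenyl-5-methyl-2-(2-oxoethyl)-3-(triethylsilyloxy)cyclohexyl (2Z)-4-(acetyloxy)-2-methylbut-2-enoate | C=C[C@@]1(C)C[C@@H](OC(=O)/C(C)=C\COC(C)=O)[C@@H](CC=O)[C@@H](O[Si](CC)(CC)CC)[C@H]1C(=C)CO[Si](C)(C)C(C)(C)C | intermediate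
41 | Mannich base of 40 (C11 bearing CH2NMe2; mixture at C11) | C=C[C@@]1(C)C[C@@H](OC(=O)/C(C)=C\COC(C)=O)[C@@H](C(CN(C)C)C=O)[C@@H](O[Si](CC)(CC)CC)[C@H]1C(=C)CO[Si](C)(C)C(C)(C)C | intermediate (not isolated)
42 | (1R,2R,3S,4R,5R)-4-[3-(TBSO)prop-1-en-2-yl]-5-ethenyl-5-methyl-2-(3-oxoprop-1-en-2-yl)-3-(triethylsilyloxy)cyclohexyl (2Z)-4-(acetyloxy)-2-methylbut-2-enoate | C=C[C@@]1(C)C[C@@H](OC(=O)/C(C)=C\COC(C)=O)[C@@H](C(=C)C=O)[C@@H](O[Si](CC)(CC)CC)[C@H]1C(=C)CO[Si](C)(C)C(C)(C)C | intermediate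
43 | 2-[(1R,2S,3R,4R,6R)-6-{[(2Z)-4-(acetyloxy)-2-methylbut-2-enoyl]oxy}-3-[3-(TBSO)prop-1-en-2-yl]-4-ethenyl-4-methyl-2-(triethylsilyloxy)cyclohexyl]prop-2-enoic acid | C=C[C@@]1(C)C[C@@H](OC(=O)/C(C)=C\COC(C)=O)[C@@H](C(=C)C(=O)O)[C@@H](O[Si](CC)(CC)CC)[C@H]1C(=C)CO[Si](C)(C)C(C)(C)C | intermediate
44 | 2-[(1S,2S,3R,4R,6R)-6-{[(2Z)-4-(acetyloxy)-2-methylbut-2-enoyl]oxy}-4-ethenyl-2-hydroxy-3-(3-hydroxyprop-1-en-2-yl)-4-methylcyclohexyl]prop-2-enoic acid | C=C[C@@]1(C)C[C@@H](OC(=O)/C(C)=C\COC(C)=O)[C@@H](C(=C)C(=O)O)[C@@H](O)[C@H]1C(=C)CO | target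

**Step count and risks**

Total step count: 26. Longest linear sequence: 17 steps (steps 1–3 or 4–6, then 13–26), which is below two thirds of 26. Fragment C (steps 7–12) enters at step 22 and bromide 26 at step 15.

Steps most likely to fail:

Step 14. The boron enolate of a silyl-ether-bearing β,γ-unsaturated ester may form sluggishly, and the rearrangement to a quaternary centre may give insufficient enantio- or diastereoselectivity. Fallback, setting out from 21 and coming back at 25: enolise 21 with LiN(i-Pr)2 in THF/DMPU and trap with Me3SiCl to give the (Z)-trimethylsilyl ketene acetal F1. This rearranges on warming through the same chair to the racemic acid, that is 23 together with the enantiomeric acid F2. The racemate is resolved by crystallising the 1-phenylethan-1-aminium salt F3 of 23, formed with enantiopure amine of the appropriate handedness. Citric acid releases 23, and the AcOH/THF/H2O treatment of step 14 then gives 25.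

Step 20. The C7 cation can also give ring-contracted aldehydes, allylic alcohols or the regioisomeric ketone. Fallback, setting out from 34 and coming back at 35: oxidise 34 with Dess–Martin periodinane to the epoxy ketone F4, then treat with SmI2 in THF/MeOH at −90 °C. This cleaves the C7–O bond reductively, and the samarium enolate is protonated on the methyl face to give 35.

Step 22. The two syn-axial hydroxyls may not be differentiated well enough, and forcing conditions risk Z to E isomerisation or acyl migration. Fallback, setting out from 35 and coming back at 38: acylate the single hydroxyl of 35 with mixed anhydride 37 to give the keto ester F5, then reduce only the ketone with NaBH4/CeCl3·7H2O in MeOH at −78 °C from the methyl face, which gives 38.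

Further compounds
F1 | step 14 | (Z)-trimethylsilyl ketene acetal of 21 | C=C(CO[Si](C)(C)C(C)(C)C)/C=C(/OC/C=C(\C)CCO[Si](CC)(CC)CC)O[Si](C)(C)C
F2 | step 14 | (2S,3S)-2-[3-(TBSO)prop-1-en-2-yl]-3-methyl-3-[2-(triethylsilyloxy)ethyl]pent-4-enoic acid (enantiomer of 23) | C=C[C@]([C@@H](C(=C)CO[Si](C)(C)C(C)(C)C)C(=O)O)(C)CCO[Si](CC)(CC)CC
F3 | step 14 | 1-phenylethan-1-aminium salt of 23 (cation drawn without its configuration) | C=C[C@@]([C@H](C(=C)CO[Si](C)(C)C(C)(C)C)C(=O)[O-])(C)CCO[Si](CC)(CC)CC.CC([NH3+])c1ccccc1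
F4 | step 20 | epoxy ketone (2-oxo analogue of 34: 3-[3-(TBSO)prop-1-en-2-yl]-1-(1,3-dioxolan-2-ylmethyl)-4-ethenyl-4-methyl-7-oxabicyclo[4.1.0]heptan-2-one, configuration as in 34) | C=C[C@@]1(C)C[C@H]2O[C@@]2(CC3OCCO3)C(=O)[C@H]1C(=C)CO[Si](C)(C)C(C)(C)C
F5 | step 22 | keto ester (3-oxo analogue of 38: 8-O-acyl derivative of 35, configuration as in 35) | C=C[C@@]1(C)C[C@@H](OC(=O)/C(C)=C\COC(C)=O)[C@@H](CC2OCCO2)C(=O)[C@H]1C(=C)CO[Si](C)(C)C(C)(C)C
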